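**Retrosynthetic overview**
1. Target 27 ⇐ hexasilyl ether 26 ⇐ chromone ketone 20 + arylboronic acid 25. The base-labile flavanone C2 centre is made last, by Pd/PyOX asymmetric 1,4-addition, after every strongly basic step.
2. Key disconnection: the aryl ketone C(=O)–Ar bond of 20 ⇐ ring aldehyde 12, reversed in polarity as its N-tert-butylhydrazone 13 (acyl-anion equivalent), + aryl bromide 17 under Pd. Two electrophilic carbons are joined, and no organometallic has to choose between CHO and the chromone C=O.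
3. Cyclohexene 12 ⇐ exo-selective, iminium-catalysed Diels–Alder reaction of chromonyl diene 8 with enal 11; this sets the three ring stereocentres.
4. Diene 8 ⇐ Heck coupling of 6-iodochromone 6 with myrcene 7; 6 ⇐ phloroacetophenone 1 via chromone 3 and 5-OH-directed iodination. Fragments 11, 17 and 25 come from 2,4-dihydroxybenzaldehyde, 4-bromophenol + prenyl bromide, and 4-bromoresorcinol.
5. Ring order: chromone pyranone ring (step 1) → cyclohexene (step 8) → dihydropyranone stereocentre by conjugate addition (step 15); the benzene rings are bought.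

Assumption: the SMILES is read as the (2S)-flavanone carrying the (1R,5S,6R) all-trans cyclohexene (aroyl group trans to both neighbouring aryl groups). TIPS = triisopropylsilyl, TBS = tert-butyldimethylsilyl.

**Route**

Step 1
Reactants: 1 2',4',6'-trihydroxyacetophenone
Product: 3 5,7-dihydroxy-4H-chromen-4-one, via 4-ethoxy-5,7-dihydroxychromenylium perchlorate 2 (not isolated)
Conditions: HC(OEt)3, 70% HClO4, rt; then H2O, 100 °C
Reagents that add atoms: triethyl orthoformate (CCOC(OCC)OCC); water (O)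
Why: Orthoformate annulation of an o-hydroxyacetophenone (C-formylation of the methyl ketone, ring closure to the chromenylium salt, hydrolysis) is the classical route to 2,3-unsubstituted chromones, and no stereocentre is formed.

Step 2
Reactants: 3 5,7-dihydroxy-4H-chromen-4-one
Product: 4 5-hydroxy-7-(triisopropylsilyloxy)-4H-chromen-4-one
Conditions: TIPSCl (1.05 equiv), imidazole, DMF, 0 °C
Reagents that add atoms: triisopropylsilyl chloride (CC(C)[Si](Cl)(C(C)C)C(C)C)
Why: Chemoselective silyl ether formation, because the 7-OH is the acidic, unhindered phenol whereas the 5-OH is deactivated by its hydrogen bond to C4=O.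

Step 3
Reactants: 4 5-hydroxy-7-(triisopropylsilyloxy)-4H-chromen-4-one
Product: 5 5-hydroxy-6-iodo-7-(triisopropylsilyloxy)-4H-chromen-4-one
Conditions: BnMe3N·ICl2, CaCO3, CH2Cl2–MeOH, rt
Reagents that add atoms: benzyltrimethylammonium dichloroiodate (C[N+](C)(C)Cc1ccccc1.Cl[I-]Cl)
Why: Electrophilic aromatic iodination is directed ortho to the free, chelated 5-OH, which gives the 6-iodide (not C8 or C3) as established for 5-hydroxy-7-alkoxyflavones and fixes the attachment regiochemistry.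

Step 4
Reactants: 5 5-hydroxy-6-iodo-7-(triisopropylsilyloxy)-4H-chromen-4-one
Product: 6 6-iodo-4-oxo-7-(triisopropylsilyloxy)-4H-chromen-5-yl acetate
Conditions: Ac2O, Et3N, DMAP (cat.), CH2Cl2, rt
Reagents that add atoms: acetic anhydride (CC(=O)OC(C)=O)
Why: DMAP-catalysed O-acylation masks the phenol next to iodine so that the π-allylpalladium species of the next step cannot be trapped by oxygen (Larock-type annulation); the acetate is temporary and is lost in step 12.

Step 5
Reactants: 6 6-iodo-4-oxo-7-(triisopropylsilyloxy)-4H-chromen-5-yl acetate; 7 β-myrcene (3 equiv)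
Product: 8 6-[(1E)-7-methyl-3-methylideneocta-1,6-dien-1-yl]-4-oxo-7-(triisopropylsilyloxy)-4H-chromen-5-yl acetate
Conditions: Pd(OAc)2 (10 mol%), P(o-tol)3, Et3N, DMF, 90 °C
Reagents that add atoms: none
Why: Mizoroki–Heck reaction in which ArPd adds to the unsubstituted vinyl terminus of myrcene and β-hydride elimination regenerates the conjugated diene with E geometry at the new styrenyl double bond.

Step 6
Reactants: 9 2,4-dihydroxybenzaldehyde
Product: 10 2,4-bis(triisopropylsilyloxy)benzaldehyde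
Conditions: TIPSOTf (2.4 equiv), 2,6-lutidine, CH2Cl2, 0 °C to rt
Reagents that add atoms: triisopropylsilyl triflate (CC(C)[Si](OS(=O)(=O)C(F)(F)F)(C(C)C)C(C)C)
Why: Silyl ether formation with the triflate also silylates the hydrogen-bonded ortho phenol, and aryl TIPS ethers are chosen because they should survive the NaOt-Bu of step 12 and come off with fluoride at the end.

Step 7
Reactants: 10 2,4-bis(triisopropylsilyloxy)benzaldehyde
Product: 11 (2E)-3-[2,4-bis(triisopropylsilyloxy)phenyl]prop-2-enal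
Conditions: Ph3P=CHCHO (1.2 equiv), toluene, 90 °C
Reagents that add atoms: (triphenylphosphoranylidene)acetaldehyde (O=CC=P(c1ccccc1)(c1ccccc1)c1ccccc1)
Why: Wittig olefination with the stabilised formylmethylene ylide gives the E enal selectively.

Step 8
Reactants: 8 6-[(1E)-7-methyl-3-methylideneocta-1,6-dien-1-yl]-4-oxo-7-(triisopropylsilyloxy)-4H-chromen-5-yl acetate; 11 (2E)-3-[2,4-bis(triisopropylsilyloxy)phenyl]prop-2-enal
Product: 12 (1R,2R,6S)-2-[5-acetoxy-4-oxo-7-(triisopropylsilyloxy)-4H-chromen-6-yl]-6-[2,4-bis(triisopropylsilyloxy)phenyl]-4-(4-methylpent-3-en-1-yl)cyclohex-3-ene-1-carbaldehyde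
Conditions: (S)-2-{bis[3,5-bis(trifluoromethyl)phenyl](triethylsilyloxy)methyl}pyrrolidine (20 mol%), CF3CO2H (20 mol%), toluene, 4 °C to rt
Reagents that add atoms: none
Why: Iminium-catalysed asymmetric Diels–Alder reaction (diarylprolinol silyl ether) in which the 1-aryl-3-alkyl diene reacts with ortho/para regiochemistry, the (S)-catalyst blocks the Re face so the diene adds to the Cα-Si/Cβ-Si face of the E enal (C1 R, C6 S), and an exo transition state, expected because the twisted 2,6-dioxygenated aryl group avoids the bulky catalyst-bound iminium, places that aryl trans to CHO (C2 R) to give the all-trans adduct, which is also the thermodynamic orientation of the enolisable formyl carbon.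

Step 9
Reactants: 12 (1R,2R,6S)-2-[5-acetoxy-4-oxo-7-(triisopropylsilyloxy)-4H-chromen-6-yl]-6-[2,4-bis(triisopropylsilyloxy)phenyl]-4-(4-methylpent-3-en-1-yl)cyclohex-3-ene-1-carbaldehyde
Product: 13 (E)-N-tert-butylhydrazone of aldehyde 12
Conditions: t-BuNHNH2·HCl, NaOAc, EtOH–CH2Cl2, rt
Reagents that add atoms: tert-butylhydrazine hydrochloride (CC(C)(C)NN.Cl)
Why: Hydrazone condensation at the aldehyde is fast at room temperature, whereas the chromone reacts with hydrazines only on heating, and the ring stereocentres are untouched.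

Step 10
Reactants: 14 4-bromophenol; 15 prenyl bromide
Product: 16 4-bromo-2-(3-methylbut-2-en-1-yl)phenol
Conditions: NaH, toluene, 0 °C to rt
Reagents that add atoms: none
Why: C-alkylation of the sodium phenoxide as a tight ion pair in a non-polar solvent favours ortho-prenylation over O-alkylation, and the para position is blocked by bromine.

Step 11
Reactants: 16 4-bromo-2-(3-methylbut-2-en-1-yl)phenol
Product: 17 [4-bromo-2-(3-methylbut-2-en-1-yl)phenoxy]triisopropylsilane
Conditions: TIPSCl, imidazole, DMF, rt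
Reagents that add atoms: triisopropylsilyl chloride (CC(C)[Si](Cl)(C(C)C)C(C)C)
Why: Silyl ether formation gives a base-tolerant, fluoride-labile protecting group on the phenol.

Step 12
Reactants: 13 (E)-N-tert-butylhydrazone of aldehyde 12; 17 [4-bromo-2-(3-methylbut-2-en-1-yl)phenoxy]triisopropylsilane
Product: 20 [(1R,2R,6S)-2-[5-hydroxy-4-oxo-7-(triisopropylsilyloxy)-4H-chromen-6-yl]-6-[2,4-bis(triisopropylsilyloxy)phenyl]-4-(4-methylpent-3-en-1-yl)cyclohex-3-en-1-yl][3-(3-methylbut-2-en-1-yl)-4-(triisopropylsilyloxy)phenyl]methanone, via azo adduct 18 (not isolated), via ketone N-tert-butylhydrazone 19 (not isolated)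
Conditions: Pd2(dba)3 (2.5 mol%), DPEphos (6 mol%), NaOt-Bu (3.5 equiv), toluene, 80 °C; then 1 M aq. HCl, THF, rt
Reagents that add atoms: water (O)
Why: Pd-catalysed coupling of an N-tert-butylhydrazone as acyl-anion equivalent with an aryl bromide (Hartwig-type): the hydrazonide is C-arylated at the former aldehyde carbon to azo compound 18, which tautomerises to hydrazone 19 and is hydrolysed to the ketone, so the two electrophilic carbons (CHO and C–Br) are joined without touching the chromone carbonyl; NaOt-Bu also removes the temporary acetate, and the carbon α to the new ketone keeps its thermodynamic all-trans orientation (C1 R).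

Step 13
Reactants: 21 4-bromoresorcinol
Product: 22 1-bromo-2,4-bis(tert-butyldimethylsilyloxy)benzene
Conditions: TBSCl (2.3 equiv), imidazole, DMF, rt
Reagents that add atoms: tert-butyldimethylsilyl chloride (CC(C)(C)[Si](C)(C)Cl)
Why: Silyl ether formation; the smaller TBS group is chosen so the ortho-silyloxy boronic acid can still transmetalate, and it meets no strong base afterwards.

Step 14
Reactants: 22 1-bromo-2,4-bis(tert-butyldimethylsilyloxy)benzene
Product: 25 [2,4-bis(tert-butyldimethylsilyloxy)phenyl]boronic acid, via aryllithium 23 (not isolated), via lithium aryltriisopropoxyborate 24 (not isolated)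
Conditions: B(Oi-Pr)3, n-BuLi, THF, −78 °C (in situ quench); then 1 M HCl to pH 5
Reagents that add atoms: triisopropyl borate (CC(C)OB(OC(C)C)OC(C)C); water (O)
Why: Bromine–lithium exchange with in situ borate trapping (borylation), where trapping at −78 °C outruns retro-Brook silyl migration of the ortho-lithiated aryl silyl ether.

Step 15
Reactants: 20 [(1R,2R,6S)-2-[5-hydroxy-4-oxo-7-(triisopropylsilyloxy)-4H-chromen-6-yl]-6-[2,4-bis(triisopropylsilyloxy)phenyl]-4-(4-methylpent-3-en-1-yl)cyclohex-3-en-1-yl][3-(3-methylbut-2-en-1-yl)-4-(triisopropylsilyloxy)phenyl]methanone; 25 [2,4-bis(tert-butyldimethylsilyloxy)phenyl]boronic acid (3 equiv)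
Product: 26 (2S)-2-[2,4-bis(tert-butyldimethylsilyloxy)phenyl]-6-[(1R,5S,6R)-5-[2,4-bis(triisopropylsilyloxy)phenyl]-3-(4-methylpent-3-en-1-yl)-6-[3-(3-methylbut-2-en-1-yl)-4-(triisopropylsilyloxy)benzoyl]cyclohex-2-en-1-yl]-5-hydroxy-7-(triisopropylsilyloxy)-2,3-dihydro-4H-chromen-4-one
Conditions: Pd(OCOCF3)2 (10 mol%), (R)-t-BuPyOX (12 mol%), NH4PF6 (30 mol%), H2O (5 equiv), ClCH2CH2Cl, 60 °C
Reagents that add atoms: none
Why: Pd(II)/PyOX-catalysed asymmetric conjugate addition of an arylboronic acid to a chromone (Stoltz-type) runs without base, so the flavanone centre is created last and is never exposed to conditions that open the ring; the ligand alone controls C2 (2S), the (R)-ligand being chosen by analogy with cyclic enones, where the (S)-ligand gives the (R)-β-aryl ketone, and the remote cyclohexene centres exert no bias.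

Step 16
Reactants: 26 (2S)-2-[2,4-bis(tert-butyldimethylsilyloxy)phenyl]-6-[(1R,5S,6R)-5-[2,4-bis(triisopropylsilyloxy)phenyl]-3-(4-methylpent-3-en-1-yl)-6-[3-(3-methylbut-2-en-1-yl)-4-(triisopropylsilyloxy)benzoyl]cyclohex-2-en-1-yl]-5-hydroxy-7-(triisopropylsilyloxy)-2,3-dihydro-4H-chromen-4-one
Product: 27 (2S)-2-(2,4-dihydroxyphenyl)-6-[(1R,5S,6R)-5-(2,4-dihydroxyphenyl)-6-[4-hydroxy-3-(3-methylbut-2-en-1-yl)benzoyl]-3-(4-methylpent-3-en-1-yl)cyclohex-2-en-1-yl]-5,7-dihydroxy-2,3-dihydro-4H-chromen-4-one (CNP0235243.2)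
Conditions: HF·pyridine, excess pyridine, THF, 0 °C to rt
Reagents that add atoms: none
Why: Fluoride-mediated desilylation under buffered, non-basic conditions removes all six aryl silyl ethers without opening the flavanone (no C2 epimerisation), without disturbing the ketone α-centre and without acid-induced cyclisation of phenols onto the prenyl or ring olefins.

**Compound list**
1 | 2',4',6'-trihydroxyacetophenone | CC(=O)c1c(O)cc(O)cc1O | starting material
2 | 4-ethoxy-5,7-dihydroxychromenylium perchlorate | CCOc1cc[o+]c2cc(O)cc(O)c12.[O-]Cl(=O)(=O)=O | intermediate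
3 | 5,7-dihydroxy-4H-chromen-4-one | O=c1ccoc2cc(O)cc(O)c12 | intermediate
4 | 5-hydroxy-7-(triisopropylsilyloxy)-4H-chromen-4-one | O=c1ccoc2cc(O[Si](C(C)C)(C(C)C)C(C)C)cc(O)c12 | intermediate
5 | 5-hydroxy-6-iodo-7-(triisopropylsilyloxy)-4H-chromen-4-one | O=c1ccoc2cc(O[Si](C(C)C)(C(C)C)C(C)C)c(I)c(O)c12 | intermediate
6 | 6-iodo-4-oxo-7-(triisopropylsilyloxy)-4H-chromen-5-yl acetate | CC(=O)Oc1c(I)c(O[Si](C(C)C)(C(C)C)C(C)C)cc2occc(=O)c12 | intermediate
7 | β-myrcene (7-methyl-3-methylideneocta-1,6-diene) | C=CC(=C)CCC=C(C)C | starting material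
8 | 6-[(1E)-7-methyl-3-methylideneocta-1,6-dien-1-yl]-4-oxo-7-(triisopropylsilyloxy)-4H-chromen-5-yl acetate | CC(C)=CCCC(=C)/C=C/c1c(OC(C)=O)c2c(=O)ccoc2cc1O[Si](C(C)C)(C(C)C)C(C)C | intermediate
9 | 2,4-dihydroxybenzaldehyde | O=Cc1ccc(O)cc1O | starting material
10 | 2,4-bis(triisopropylsilyloxy)benzaldehyde | O=Cc1ccc(O[Si](C(C)C)(C(C)C)C(C)C)cc1O[Si](C(C)C)(C(C)C)C(C)C | intermediate
11 | (2E)-3-[2,4-bis(triisopropylsilyloxy)phenyl]prop-2-enal | O=C/C=C/c1ccc(O[Si](C(C)C)(C(C)C)C(C)C)cc1O[Si](C(C)C)(C(C)C)C(C)C | intermediate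
12 | (1R,2R,6S)-2-[5-acetoxy-4-oxo-7-(triisopropylsilyloxy)-4H-chromen-6-yl]-6-[2,4-bis(triisopropylsilyloxy)phenyl]-4-(4-methylpent-3-en-1-yl)cyclohex-3-ene-1-carbaldehyde; CHO trans to both aryl groups | CC(C)=CCCC1=C[C@@H](c2c(O[Si](C(C)C)(C(C)C)C(C)C)cc3c(c2OC(C)=O)c(=O)cco3)[C@H](C=O)[C@@H](c2ccc(O[Si](C(C)C)(C(C)C)C(C)C)cc2O[Si](C(C)C)(C(C)C)C(C)C)C1 | intermediate
13 | (E)-N-tert-butylhydrazone of aldehyde 12 (same ring configuration) | CC(C)=CCCC1=C[C@@H](c2c(O[Si](C(C)C)(C(C)C)C(C)C)cc3c(c2OC(C)=O)c(=O)cco3)[C@H](/C=N/NC(C)(C)C)[C@@H](c2ccc(O[Si](C(C)C)(C(C)C)C(C)C)cc2O[Si](C(C)C)(C(C)C)C(C)C)C1 | intermediate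
14 | 4-bromophenol | Oc1ccc(Br)cc1 | starting material
15 | prenyl bromide (1-bromo-3-methylbut-2-ene) | CC(C)=CCBr | starting material
16 | 4-bromo-2-(3-methylbut-2-en-1-yl)phenol | CC(C)=CCc1cc(Br)ccc1O | intermediate
17 | [4-bromo-2-(3-methylbut-2-en-1-yl)phenoxy]triisopropylsilane | CC(C)=CCc1cc(Br)ccc1O[Si](C(C)C)(C(C)C)C(C)C | intermediate
18 | azo adduct: tert-butyldiazenyl(aryl)methyl compound from C-arylation of 13, 5-OH free, mixture at the new CH(N=N) carbon, ring configuration as in 20 | CC(C)=CCCC1=C[C@@H](c2c(O[Si](C(C)C)(C(C)C)C(C)C)cc3c(c2O)c(=O)cco3)[C@H](C(N=NC(C)(C)C)c2ccc(O[Si](C(C)C)(C(C)C)C(C)C)c(CC=C(C)C)c2)[C@@H](c2ccc(O[Si](C(C)C)(C(C)C)C(C)C)cc2O[Si](C(C)C)(C(C)C)C(C)C)C1 | intermediate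
19 | N-tert-butylhydrazone of ketone 20 | CC(C)=CCCC1=C[C@@H](c2c(O[Si](C(C)C)(C(C)C)C(C)C)cc3c(c2O)c(=O)cco3)[C@H](C(=NNC(C)(C)C)c2ccc(O[Si](C(C)C)(C(C)C)C(C)C)c(CC=C(C)C)c2)[C@@H](c2ccc(O[Si](C(C)C)(C(C)C)C(C)C)cc2O[Si](C(C)C)(C(C)C)C(C)C)C1 | intermediate
20 | [(1R,2R,6S)-2-[5-hydroxy-4-oxo-7-(triisopropylsilyloxy)-4H-chromen-6-yl]-6-[2,4-bis(triisopropylsilyloxy)phenyl]-4-(4-methylpent-3-en-1-yl)cyclohex-3-en-1-yl][3-(3-methylbut-2-en-1-yl)-4-(triisopropylsilyloxy)phenyl]methanone; all-trans | CC(C)=CCCC1=C[C@@H](c2c(O[Si](C(C)C)(C(C)C)C(C)C)cc3c(c2O)c(=O)cco3)[C@H](C(=O)c2ccc(O[Si](C(C)C)(C(C)C)C(C)C)c(CC=C(C)C)c2)[C@@H](c2ccc(O[Si](C(C)C)(C(C)C)C(C)C)cc2O[Si](C(C)C)(C(C)C)C(C)C)C1 | intermediate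
21 | 4-bromoresorcinol (4-bromobenzene-1,3-diol) | Oc1ccc(Br)c(O)c1 | starting material
22 | 1-bromo-2,4-bis(tert-butyldimethylsilyloxy)benzene | Brc1ccc(O[Si](C)(C)C(C)(C)C)cc1O[Si](C)(C)C(C)(C)C | intermediate
23 | [2,4-bis(tert-butyldimethylsilyloxy)phenyl]lithium | [Li]c1ccc(O[Si](C)(C)C(C)(C)C)cc1O[Si](C)(C)C(C)(C)C | intermediate
24 | lithium [2,4-bis(tert-butyldimethylsilyloxy)phenyl]triisopropoxyborate | [Li+].CC(C)O[B-](OC(C)C)(OC(C)C)c1ccc(O[Si](C)(C)C(C)(C)C)cc1O[Si](C)(C)C(C)(C)C | intermediate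
25 | [2,4-bis(tert-butyldimethylsilyloxy)phenyl]boronic acid | OB(O)c1ccc(O[Si](C)(C)C(C)(C)C)cc1O[Si](C)(C)C(C)(C)C | intermediate
26 | (2S)-2-[2,4-bis(tert-butyldimethylsilyloxy)phenyl]-6-[(1R,5S,6R)-5-[2,4-bis(triisopropylsilyloxy)phenyl]-3-(4-methylpent-3-en-1-yl)-6-[3-(3-methylbut-2-en-1-yl)-4-(triisopropylsilyloxy)benzoyl]cyclohex-2-en-1-yl]-5-hydroxy-7-(triisopropylsilyloxy)-2,3-dihydro-4H-chromen-4-one | CC(C)=CCCC1=C[C@@H](c2c(O[Si](C(C)C)(C(C)C)C(C)C)cc3c(c2O)C(=O)C[C@@H](c2ccc(O[Si](C)(C)C(C)(C)C)cc2O[Si](C)(C)C(C)(C)C)O3)[C@H](C(=O)c2ccc(O[Si](C(C)C)(C(C)C)C(C)C)c(CC=C(C)C)c2)[C@@H](c2ccc(O[Si](C(C)C)(C(C)C)C(C)C)cc2O[Si](C(C)C)(C(C)C)C(C)C)C1 | intermediate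
27 | (2S)-2-(2,4-dihydroxyphenyl)-6-[(1R,5S,6R)-5-(2,4-dihydroxyphenyl)-6-[4-hydroxy-3-(3-methylbut-2-en-1-yl)benzoyl]-3-(4-methylpent-3-en-1-yl)cyclohex-2-en-1-yl]-5,7-dihydroxy-2,3-dihydro-4H-chromen-4-one | CC(C)=CCCC1=C[C@@H](c2c(O)cc3c(c2O)C(=O)C[C@@H](c2ccc(O)cc2O)O3)[C@H](C(=O)c2ccc(O)c(CC=C(C)C)c2)[C@@H](c2ccc(O)cc2O)C1 | target

**Totals and risks**

Total step count: 16. Longest linear sequence: 10 steps (steps 1, 2, 3, 4, 5, 8, 9, 12, 15, 16).

The three steps most likely to fail are the Diels–Alder reaction (step 8), the acyl-anion arylation (step 12) and the late asymmetric conjugate addition (step 15).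

The Diels–Alder reaction must go through the exo transition state. An endo adduct would have the two aryl groups trans to each other, and no epimerisation can correct that. The electron-rich enal may also react slowly. The fallback sets out from diene 8 and turns the normal endo preference into an advantage. Diene 8 is combined with (2E)-3-(4,4,5,5-tetramethyl-1,3,2-dioxaborolan-2-yl)prop-2-enal F1 and the (R)-enantiomer of the same catalyst. This should give the endo pinacolboronate aldehyde F2, with CHO cis to the chromonyl group and trans to boron. NaIO4 in aqueous HCl–THF cleaves the pinacol ester to the boronic acid F3. A stereoinvertive Pd-catalysed Suzuki–Miyaura coupling of this secondary alkylboron (a β-formyl boron homoenolate; Pd/P(t-Bu)3 precatalyst, K2CO3, toluene–H2O, 100 °C) with 1-bromo-2,4-bis(triisopropylsilyloxy)benzene F4 then puts the aryl group cis to the chromonyl group. The carbonate removes the acetate and epimerises the formyl-bearing carbon in the same pot, giving the all-trans 5-hydroxy aldehyde F5. Its tert-butylhydrazone F6 is taken through the conditions of step 12, and the route is rejoined at 20.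

The hydrazone arylation may stall on this hindered, α-branched substrate, or NaOt-Bu may attack the chromone or the silyl ethers. The fallback sets out from aldehyde 12 (with bromide 17) and replaces the polar acyl-anion coupling by direct aldehyde C–H arylation through an acyl–nickel species (Ir photocatalyst, NiBr2·dtbbpy, quinuclidine as hydrogen-atom-transfer catalyst, K2CO3, dioxane, blue light, rt). This needs no strong base and gives the 5-O-acetyl ketone F7. Hydrazinium acetate in DMF removes the acetate, and the route is rejoined at 20.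

The conjugate addition uses an ortho-silyloxy boronic acid prone to protodeboronation, on a precious substrate whose olefins could undergo Heck-type side reactions. If yield or selectivity is poor, the fallback sets out from 20 (with 25) and gives up catalyst control. A non-selective Rh(I)-catalysed 1,4-addition ([Rh(cod)Cl]2, K3PO4, dioxane–H2O) gives 26 together with its C2 epimer F8. The two are diastereomers and are separated by chromatography. F8 is recycled by NaOAc-mediated flavanone–chalcone equilibration in EtOH and separated again, so the material converges on 26.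

Further compounds
F1 | step 8 | (2E)-3-(4,4,5,5-tetramethyl-1,3,2-dioxaborolan-2-yl)prop-2-enal | O=C/C=C/B1OC(C)(C)C(C)(C)O1
F2 | step 8 | endo adduct: 2-[5-acetoxy-4-oxo-7-(triisopropylsilyloxy)-4H-chromen-6-yl]-4-(4-methylpent-3-en-1-yl)-6-(4,4,5,5-tetramethyl-1,3,2-dioxaborolan-2-yl)cyclohex-3-ene-1-carbaldehyde, CHO cis to chromonyl and trans to boron, absolute configuration as in the SMILES | CC(C)=CCCC1=C[C@@H](c2c(O[Si](C(C)C)(C(C)C)C(C)C)cc3c(c2OC(C)=O)c(=O)cco3)[C@@H](C=O)[C@H](B2OC(C)(C)C(C)(C)O2)C1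
F3 | step 8 | boronic acid corresponding to F2 (same configuration) | CC(C)=CCCC1=C[C@@H](c2c(O[Si](C(C)C)(C(C)C)C(C)C)cc3c(c2OC(C)=O)c(=O)cco3)[C@@H](C=O)[C@H](B(O)O)C1
F4 | step 8 | 1-bromo-2,4-bis(triisopropylsilyloxy)benzene | Brc1ccc(O[Si](C(C)C)(C(C)C)C(C)C)cc1O[Si](C(C)C)(C(C)C)C(C)C
F5 | step 8 | (1R,2R,6S)-2-[5-hydroxy-4-oxo-7-(triisopropylsilyloxy)-4H-chromen-6-yl]-6-[2,4-bis(triisopropylsilyloxy)phenyl]-4-(4-methylpent-3-en-1-yl)cyclohex-3-ene-1-carbaldehyde (all-trans, 5-OH free) | CC(C)=CCCC1=C[C@@H](c2c(O[Si](C(C)C)(C(C)C)C(C)C)cc3c(c2O)c(=O)cco3)[C@H](C=O)[C@@H](c2ccc(O[Si](C(C)C)(C(C)C)C(C)C)cc2O[Si](C(C)C)(C(C)C)C(C)C)C1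
F6 | step 8 | (E)-N-tert-butylhydrazone of F5 | CC(C)=CCCC1=C[C@@H](c2c(O[Si](C(C)C)(C(C)C)C(C)C)cc3c(c2O)c(=O)cco3)[C@H](/C=N/NC(C)(C)C)[C@@H](c2ccc(O[Si](C(C)C)(C(C)C)C(C)C)cc2O[Si](C(C)C)(C(C)C)C(C)C)C1
F7 | step 12 | 5-O-acetyl derivative of ketone 20 (same configuration) | CC(C)=CCCC1=C[C@@H](c2c(O[Si](C(C)C)(C(C)C)C(C)C)cc3c(c2OC(C)=O)c(=O)cco3)[C@H](C(=O)c2ccc(O[Si](C(C)C)(C(C)C)C(C)C)c(CC=C(C)C)c2)[C@@H](c2ccc(O[Si](C(C)C)(C(C)C)C(C)C)cc2O[Si](C(C)C)(C(C)C)C(C)C)C1
F8 | step 15 | (2R)-epimer of 26 (cyclohexene configuration unchanged) | CC(C)=CCCC1=C[C@@H](c2c(O[Si](C(C)C)(C(C)C)C(C)C)cc3c(c2O)C(=O)C[C@H](c2ccc(O[Si](C)(C)C(C)(C)C)cc2O[Si](C)(C)C(C)(C)C)O3)[C@H](C(=O)c2ccc(O[Si](C(C)C)(C(C)C)C(C)C)c(CC=C(C)C)c2)[C@@H](c2ccc(O[Si](C(C)C)(C(C)C)C(C)C)cc2O[Si](C(C)C)(C(C)C)C(C)C)C1
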